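The closed flask theta holds more coupling partner, 0.0650 M, than starting material, 0.050 M, so starting material is the limiting reagent. The same amounts go into the other set-ups, in other vessels.

| setting | theta | gamma | epsilon | delta |
|---|---|---|---|---|
| starting material | 0.050 M | 0.050 M | 0.050 M | 0.050 M |
| coupling partner | 0.0650 M | 0.0650 M | 0.0650 M | 0.0650 M (fed, over 15.0 h) |
| protic impurity | 2.50 mM | 2.50 mM | 2.50 mM | 2.50 mM |
| time | 15 h |  |  | 15 h |
| remark | a closed flask charged with all of it at once and left for 15 h | one stirred flow tank at steady state, fed with the mixture as stated, mean residence time 15 h | a single well-mixed tank run continuously and read at steady state, 75.0 h in it on average | a stirred flask in which coupling partner is dosed at a steady rate over 15.0 h without added volume, worked up at 15 h |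

    starting material + coupling partner → intermediate + released group (k1 = 0.0060 M⁻¹ s⁻¹)
    intermediate → target (k2 = 3.0 × 10⁻⁵ s⁻¹)
    starting material + protic impurity → quenched substrate (k3 = 0.0016 M⁻¹ s⁻¹)
    starting material + target → side product (k4 = 0.0020 M⁻¹ s⁻¹)

- in percentages every species weighs as the starting material in it: one side product counts as two
- the stated concentrations are those of everything mixed, before any reaction; amounts are the same in each set-up
- the feed brings no volume worth counting
- run time (theta): 15 h

* the set-up with the highest amount of target at the outlet or at the end, in percent of the starting material put in ("none" if the first two lie within 2 percentage points) (theta / gamma / epsilon / delta / none)
* amount of target at the outlet or at the end, in percent of the starting material put in, theta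
* amount of target at the outlet or at the end, in percent of the starting material put in, gamma
* amount of target at the outlet or at the end, in percent of the starting material put in, epsilon
* amount of target at the outlet or at the end, in percent of the starting material put in, delta

The difference 0.0150 M is the spare partner, the charge of coupling partner less the charge of starting material. It sets how long starting material lasts beside target, which matters because target facing starting material at its charge halves in 1.9 h, shorter than the time 15 h.

Two ways give the half-life of starting material in theta. With the partner held at its charge, the coupling gives 0.49 h. With the partner held at the spare amount, it gives 2.14 h. They part by a factor of 4.37, and the first one cheats: the partner runs down towards 23.1 % of its charge as starting material goes, so the last of the starting material follows the slower clock.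

Even that clock is faster than the 6.4 h half-life of intermediate, so in theta most coupling is over before much target stands. In theta, 80.2 % of the intermediate is converted by 15 h, before losses. In epsilon, with 75.0 h in the tank on average, the same step converts 89.0 % before losses, more than in theta, so this reckoning names no winner, since it puts no figure on the losses. In delta, the dosed partner matches the starting material charge after 11.5 h, so for that long delta has no spare partner.

The forecast names theta, with 68 % for theta, below this reckoning's pre-loss figure. It gives 32 % for gamma, 46 % for epsilon and 38 % for delta, reasoning that “slow dosing keeps starting material around while target builds”.

The simulation gives theta first: theta 69.9 %, gamma 31.9 %, epsilon 46.0 %, delta 33.4 %.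

At 15.0 h, theta keeps 27 % of its coupling partner, against 23.1 % from the spare partner; the starting material that went to quenched substrate and side product accounts for 3.90 % of the partner's charge. A neighbour of theta charged with 0.12 M of starting material ends with 11.5 % of target, under the 63 % at the low end of the forecast's range for theta. Its spare partner is negative, a shortfall of 0.0550 M, so the partner covers 54.2 % of the starting material. At the end, coupling partner stands at 0 %, target, intermediate and half the side product's percentage sum to 54.2 %, and side product holds 62.5 % against 11.5 % for target.

All constants stand for no real mixture; the run is a simulation.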